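**Strategy**

1. Retrosynthetic cuts: first the five O‑benzyl bonds; then the C2–C1' bond between ring C of the flavanone and its 4‑hydroxyphenyl ring B, leading back to a 2‑unsubstituted chromone and an arylboronic acid; then O1–C2 and C2–C3 of that chromone, leading back to an o‑hydroxyacetophenone and a formamide acetal carbon; then the ether bond between the C6 oxygen of the flavanone ring A and C4' of the flavone ring B, leading back to a 5‑hydroxyacetophenone and a 4'‑iodoflavone. Both halves come from 2,4,6‑trihydroxyacetophenone.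
2. Forward ring order: the flavone pyranone is closed first (chalcone, oxidative cyclisation), the halves are joined through the diaryl ether, the chromone pyranone is closed next, and ring B is attached to C2 last, before global debenzylation.
3. Enabling feature: the only stereocentre, C2 of the flavanone ring C, is β to the C4 ketone and carries ring B, whereas C2 of the flavone pyranone is already arylated. A conjugate arylation therefore reacts only at the C2–H chromone of an otherwise achiral bis‑pyranone.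
4. Stereochemistry: (2S) is set by the chiral bisphosphine on rhodium in that arylation (aryl to the Re face of C2) and is kept by a base‑free end game.

Key step: step 8

Remark: the target's single stereocentre is read as (2S); the ligand antipode in step 8 is assigned by the quadrant model for biaryl‑bisphosphine–rhodium additions to six‑membered enones and should be confirmed on 5,7‑bis(benzyloxy)chromone before the real substrate is committed.

**Route**

Step 1
Reactants: 1 2,4,6‑trihydroxyacetophenone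
Product: 2 2‑hydroxy‑4,6‑bis(benzyloxy)acetophenone
Conditions: BnBr (2.05 equiv), K2CO3, DMF, rt
Reagents that add atoms: benzyl bromide, BrCc1ccccc1
Why: Williamson O‑alkylation in which the 4‑OH and one ortho OH react first, so that with two equivalents of benzyl bromide and a mild base the hydroxyl hydrogen‑bonded to the acetyl carbonyl should be left free.

Step 2
Reactants: 2 2‑hydroxy‑4,6‑bis(benzyloxy)acetophenone; 3 4‑iodobenzaldehyde
Product: 4 (E)‑2'‑hydroxy‑4',6'‑bis(benzyloxy)‑4‑iodochalcone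
Conditions: KOH, EtOH/THF, rt
Reagents that add atoms: none
Why: Claisen–Schmidt condensation of the acetophenone enolate with a non‑enolisable aldehyde, the aldol dehydrating by E1cB to the (E)‑enone while the aryl iodide and benzyl ethers are inert to ethanolic KOH.

Step 3
Reactants: 4 (E)‑2'‑hydroxy‑4',6'‑bis(benzyloxy)‑4‑iodochalcone
Product: 5 5,7‑bis(benzyloxy)‑4'‑iodoflavone
Conditions: I2 (10 mol%), DMSO, 120 °C
Reagents that add atoms: none
Why: Iodine‑catalysed oxidative cyclisation of a 2'‑hydroxychalcone, a standard flavone synthesis in which the phenol closes the pyranone 6‑endo onto the enone β‑carbon and DMSO reoxidises the HI formed, the aryl iodide and (with only catalytic iodine) the benzyl ethers being expected to survive.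

Step 4
Reactants: 2 2‑hydroxy‑4,6‑bis(benzyloxy)acetophenone
Product: 7 2,5‑dihydroxy‑4,6‑bis(benzyloxy)acetophenone, via potassium aryl sulfate 6 (not isolated)
Conditions: K2S2O8, aq NaOH/pyridine, 0 °C to rt; then aq HCl, 80 °C
Reagents that add atoms: potassium peroxodisulfate, [K+].[K+].[O-]S(=O)(=O)OOS(=O)(=O)[O-]
Why: Elbs persulfate oxidation, in which the phenoxide of 2 attacks the peroxide oxygen through the carbon para to its own oxygen (C5, between the two benzyloxy groups) and the resulting aryl sulfate is hydrolysed by warm dilute acid to the hydroquinone, unreacted 2 being recoverable before the hydrolysis.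

Step 5
Reactants: 5 5,7‑bis(benzyloxy)‑4'‑iodoflavone; 7 2,5‑dihydroxy‑4,6‑bis(benzyloxy)acetophenone
Product: 8 2‑{4‑[3‑acetyl‑2,6‑bis(benzyloxy)‑4‑hydroxyphenoxy]phenyl}‑5,7‑bis(benzyloxy)‑4H‑chromen‑4‑one
Conditions: CuI (10 mol%), picolinic acid (20 mol%), K3PO4, degassed DMSO, 90 °C, argon
Reagents that add atoms: none
Why: Ullmann‑type copper‑catalysed C–O coupling with the CuI/picolinic acid system, which arylates di‑ortho‑substituted phenols with aryl iodides; the 2‑OH, hydrogen‑bonded to the acetyl group and as its phenoxide a poorly nucleophilic vinylogous carboxylate, should stay free, and exclusion of air keeps the hydroquinone from oxidising.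

Step 6
Reactants: 8 2‑{4‑[3‑acetyl‑2,6‑bis(benzyloxy)‑4‑hydroxyphenoxy]phenyl}‑5,7‑bis(benzyloxy)‑4H‑chromen‑4‑one
Product: 9 (E)‑1‑{2,4‑bis(benzyloxy)‑3‑[4‑(5,7‑bis(benzyloxy)‑4‑oxo‑4H‑chromen‑2‑yl)phenoxy]‑6‑hydroxyphenyl}‑3‑(dimethylamino)prop‑2‑en‑1‑one
Conditions: Me2NCH(OMe)2 (3 equiv), toluene, 100 °C
Reagents that add atoms: N,N‑dimethylformamide dimethyl acetal, COC(OC)N(C)C
Why: Condensation of the only CH‑acidic site, the acetyl methyl group, with the formamide acetal should give the (E)‑enaminone, the usual first stage of the enaminone route to 2,3‑unsubstituted chromones.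

Step 7
Reactants: 9 (E)‑enaminone of step 6
Product: 10 5,7‑bis(benzyloxy)‑6‑{4‑[5,7‑bis(benzyloxy)‑4‑oxo‑4H‑chromen‑2‑yl]phenoxy}‑4H‑chromen‑4‑one
Conditions: conc. HCl, CH2Cl2, rt
Reagents that add atoms: none
Why: Acid‑promoted 6‑endo oxa‑Michael addition of the 2‑OH to the protonated enaminone followed by loss of dimethylamine gives the chromone (enaminone chromone synthesis) under conditions that should neither cleave benzyl ethers nor affect the flavone.

Step 8
Reactants: 10 5,7‑bis(benzyloxy)‑6‑{4‑[5,7‑bis(benzyloxy)‑4‑oxo‑4H‑chromen‑2‑yl]phenoxy}‑4H‑chromen‑4‑one; 11 4‑(benzyloxy)phenylboronic acid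
Product: 12 (2S)‑5,7‑bis(benzyloxy)‑2‑[4‑(benzyloxy)phenyl]‑6‑{4‑[5,7‑bis(benzyloxy)‑4‑oxo‑4H‑chromen‑2‑yl]phenoxy}‑2,3‑dihydro‑4H‑chromen‑4‑one
Conditions: [Rh(OH)(cod)]2 (2.5 mol%), (S)‑MeO‑F12‑BIPHEP [(S)‑6,6'‑dimethoxy‑2,2'‑bis{bis(3,4,5‑trifluorophenyl)phosphino}‑1,1'‑biphenyl] (5.5 mol%), 11 (4 equiv, in portions), toluene/H2O 10:1, 30 °C
Reagents that add atoms: none
Why: Transmetalation of 11 to the hydroxorhodium–bisphosphine complex gives a chiral aryl complex of monovalent rhodium that carbometalates the C2=C3 bond of the 2‑unsubstituted chromone in 10 with the aryl group going to C2, and the resulting rhodium oxa‑π‑allyl enolate is protonated by water faster than it can expel the ring oxygen, which regenerates Rh–OH. The closest known reaction type is the rhodium‑catalysed asymmetric 1,4‑addition of arylboronic acids to chromones with electron‑poor biaryl bisphosphines (Hayashi–Miyaura conjugate arylation), which is established for 5,7‑dioxygenated flavanones. The step closes no ring; it forms only the C2–C1' bond between ring C and ring B. The new C2 stereocentre is controlled by the ligand, the (S)‑antipode being chosen to block the Si face so that the aryl group adds to the Re face of C2 and gives the (2S)‑flavanone. Chemoselectivity between the two pyranones comes from the substrate, because the flavone C2 already bears an aryl group and is a β,β‑disubstituted enone that resists insertion, while the electron‑poor ligand suppresses 1,2‑addition to the ketones. All phenols are benzylated and no halide remains, so nothing chelates or oxidatively adds to the catalyst, and the base‑free medium should keep the flavanone from ring‑opening racemisation.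

Step 9
Reactants: 12 penta‑O‑benzyl (2S)‑flavanone of step 8
Product: 13 (2S)‑5,7‑dihydroxy‑2‑(4‑hydroxyphenyl)‑6‑[4‑(5,7‑dihydroxy‑4‑oxo‑4H‑chromen‑2‑yl)phenoxy]‑2,3‑dihydro‑4H‑chromen‑4‑one (CNP0206535.1)
Conditions: H2 (1 atm), 10% Pd/C, THF/MeOH, rt, stopped at the calculated uptake
Reagents that add atoms: none
Why: Catalytic hydrogenolysis of the five aryl benzyl ethers under neutral conditions should outpace reduction of the flavone C2=C3 bond, the aryl ketones and the benzylic C2–O bond of the flavanone, and it involves no base, so the C2 centre cannot racemise by ring opening.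

**Compound list**

1 | 2,4,6‑trihydroxyacetophenone | CC(=O)c1c(O)cc(O)cc1O | starting material
2 | 2‑hydroxy‑4,6‑bis(benzyloxy)acetophenone | CC(=O)c1c(O)cc(OCc2ccccc2)cc1OCc1ccccc1 | intermediate
3 | 4‑iodobenzaldehyde | O=Cc1ccc(I)cc1 | starting material
4 | (E)‑2'‑hydroxy‑4',6'‑bis(benzyloxy)‑4‑iodochalcone | O=C(/C=C/c1ccc(I)cc1)c1c(O)cc(OCc2ccccc2)cc1OCc1ccccc1 | intermediate
5 | 5,7‑bis(benzyloxy)‑4'‑iodoflavone | O=c1cc(-c2ccc(I)cc2)oc2cc(OCc3ccccc3)cc(OCc3ccccc3)c12 | intermediate
6 | potassium 3‑acetyl‑2,6‑bis(benzyloxy)‑4‑hydroxyphenyl sulfate | CC(=O)c1c(O)cc(OCc2ccccc2)c(OS(=O)(=O)[O-])c1OCc1ccccc1.[K+] | intermediate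
7 | 2,5‑dihydroxy‑4,6‑bis(benzyloxy)acetophenone | CC(=O)c1c(O)cc(OCc2ccccc2)c(O)c1OCc1ccccc1 | intermediate
8 | 2‑{4‑[3‑acetyl‑2,6‑bis(benzyloxy)‑4‑hydroxyphenoxy]phenyl}‑5,7‑bis(benzyloxy)‑4H‑chromen‑4‑one | CC(=O)c1c(O)cc(OCc2ccccc2)c(Oc2ccc(-c3cc(=O)c4c(OCc5ccccc5)cc(OCc5ccccc5)cc4o3)cc2)c1OCc1ccccc1 | intermediate
9 | (E)‑1‑{2,4‑bis(benzyloxy)‑3‑[4‑(5,7‑bis(benzyloxy)‑4‑oxo‑4H‑chromen‑2‑yl)phenoxy]‑6‑hydroxyphenyl}‑3‑(dimethylamino)prop‑2‑en‑1‑one | CN(C)/C=C/C(=O)c1c(O)cc(OCc2ccccc2)c(Oc2ccc(-c3cc(=O)c4c(OCc5ccccc5)cc(OCc5ccccc5)cc4o3)cc2)c1OCc1ccccc1 | intermediate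
10 | 5,7‑bis(benzyloxy)‑6‑{4‑[5,7‑bis(benzyloxy)‑4‑oxo‑4H‑chromen‑2‑yl]phenoxy}‑4H‑chromen‑4‑one | O=c1ccoc2cc(OCc3ccccc3)c(Oc3ccc(-c4cc(=O)c5c(OCc6ccccc6)cc(OCc6ccccc6)cc5o4)cc3)c(OCc3ccccc3)c12 | intermediate
11 | 4‑(benzyloxy)phenylboronic acid | OB(O)c1ccc(OCc2ccccc2)cc1 | starting material
12 | (2S)‑5,7‑bis(benzyloxy)‑2‑[4‑(benzyloxy)phenyl]‑6‑{4‑[5,7‑bis(benzyloxy)‑4‑oxo‑4H‑chromen‑2‑yl]phenoxy}‑2,3‑dihydro‑4H‑chromen‑4‑one | O=C1C[C@@H](c2ccc(OCc3ccccc3)cc2)Oc2cc(OCc3ccccc3)c(Oc3ccc(-c4cc(=O)c5c(OCc6ccccc6)cc(OCc6ccccc6)cc5o4)cc3)c(OCc3ccccc3)c21 | intermediate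
13 | (2S)‑5,7‑dihydroxy‑2‑(4‑hydroxyphenyl)‑6‑[4‑(5,7‑dihydroxy‑4‑oxo‑4H‑chromen‑2‑yl)phenoxy]‑2,3‑dihydro‑4H‑chromen‑4‑one (CNP0206535.1) | O=C1C[C@@H](c2ccc(O)cc2)Oc2cc(O)c(Oc3ccc(-c4cc(=O)c5c(O)cc(O)cc5o4)cc3)c(O)c21 | target

**Step count**

Total: 9 steps. Longest linear sequence: 8 steps from 1 (steps 1, 2, 3, 5, 6, 7, 8, 9); step 4 is the second branch from 2.

**Steps most likely to fail**

Step 8. Insertion into the electron‑rich 5,6,7‑trioxygenated chromone may be slow enough for protodeboronation of the boronic acid to win, or the facial discrimination may fall short. The fallback gives up the catalytic arylation and sets out from 8. Claisen–Schmidt condensation of 8 with 4‑(benzyloxy)benzaldehyde (KOH, EtOH/THF, rt) should give the (E)‑2'‑hydroxychalcone F1. Heating with NaOAc in EtOH should close it by oxa‑Michael addition to the racemic penta‑O‑benzyl flavanone F2. Preparative chromatography on a polysaccharide chiral stationary phase would then separate 12 from the (R)‑enantiomer F3. F3 can be re‑equilibrated through F1 with NaOAc and resolved again. The route is rejoined at 12.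

Step 5. Reductive elimination from copper may be slow for the di‑ortho‑alkoxy phenoxide, arylation may compete at the chelated hydroxyl, or the hydroquinone may be oxidised in the basic copper medium. The fallback replaces the copper catalysis by a metal‑free arylation and sets out from 5. Oxidation of 5 with mCPBA and TsOH·H2O in MeCN, then capture with 1,3,5‑trimethoxybenzene, should give the aryl(2,4,6‑trimethoxyphenyl)iodonium tosylate F4. F4 should arylate the 5‑phenoxide of 7 (K2CO3, MeCN, 40 °C, argon) by ligand coupling at trivalent iodine, the electron‑rich trimethoxyphenyl group acting as the non‑transferred ligand. The route is rejoined at 8.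

Step 4. Conversion may be low because the lipophilic phenoxide dissolves poorly in the aqueous persulfate medium, over‑oxidation may occur, and benzyl ethers may be partly lost in the hot acid hydrolysis. The fallback sets out from 2 and avoids both the sulfate ester and hot acid. Teuber oxidation of 2 with Fremy's salt, (KO3S)2NO, in KH2PO4‑buffered aqueous acetone should give 2‑acetyl‑3,5‑bis(benzyloxy)‑1,4‑benzoquinone F5. F5 is reduced at once with Na2S2O4 (EtOAc/H2O, rt) to the hydroquinone. The route is rejoined at 7.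

**Further compounds**

F1 | step 8 | (E)‑1‑{2,4‑bis(benzyloxy)‑3‑[4‑(5,7‑bis(benzyloxy)‑4‑oxo‑4H‑chromen‑2‑yl)phenoxy]‑6‑hydroxyphenyl}‑3‑[4‑(benzyloxy)phenyl]prop‑2‑en‑1‑one | O=C(/C=C/c1ccc(OCc2ccccc2)cc1)c1c(O)cc(OCc2ccccc2)c(Oc2ccc(-c3cc(=O)c4c(OCc5ccccc5)cc(OCc5ccccc5)cc4o3)cc2)c1OCc1ccccc1
F2 | step 8 | racemic 5,7‑bis(benzyloxy)‑2‑[4‑(benzyloxy)phenyl]‑6‑{4‑[5,7‑bis(benzyloxy)‑4‑oxo‑4H‑chromen‑2‑yl]phenoxy}‑2,3‑dihydro‑4H‑chromen‑4‑one | O=C1CC(c2ccc(OCc3ccccc3)cc2)Oc2cc(OCc3ccccc3)c(Oc3ccc(-c4cc(=O)c5c(OCc6ccccc6)cc(OCc6ccccc6)cc5o4)cc3)c(OCc3ccccc3)c21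
F3 | step 8 | (2R)‑5,7‑bis(benzyloxy)‑2‑[4‑(benzyloxy)phenyl]‑6‑{4‑[5,7‑bis(benzyloxy)‑4‑oxo‑4H‑chromen‑2‑yl]phenoxy}‑2,3‑dihydro‑4H‑chromen‑4‑one | O=C1C[C@H](c2ccc(OCc3ccccc3)cc2)Oc2cc(OCc3ccccc3)c(Oc3ccc(-c4cc(=O)c5c(OCc6ccccc6)cc(OCc6ccccc6)cc5o4)cc3)c(OCc3ccccc3)c21
F4 | step 5 | [4‑(5,7‑bis(benzyloxy)‑4‑oxo‑4H‑chromen‑2‑yl)phenyl](2,4,6‑trimethoxyphenyl)iodonium 4‑methylbenzenesulfonate | COc1cc(OC)c([I+]c2ccc(-c3cc(=O)c4c(OCc5ccccc5)cc(OCc5ccccc5)cc4o3)cc2)c(OC)c1.Cc1ccc(S(=O)(=O)[O-])cc1
F5 | step 4 | 2‑acetyl‑3,5‑bis(benzyloxy)cyclohexa‑2,5‑diene‑1,4‑dione | CC(=O)C1=C(OCc2ccccc2)C(=O)C(OCc2ccccc2)=CC1=O
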